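**Plan**

- Numbering: in ring A (the epoxycyclohexane) C1 carries the linker CH2, C2 the isopropenyl group, C5 the methyl group and C5/C6 the epoxide; in ring B (the bromohydrin ring) C1′ is the methine on the linker, C3′ is CHBr and C4′ is C(OH)CH3.
- Cuts, last bond first: the two epoxide C–O bonds of ring A; C4′–CH3 and C3′–Br; the linker C=CH2 (back to a ketone); both ring-B bonds at C1′ (C1′–C2′ and C1′–C6′); the keto ester C–C bond; the carvone C6–CH2 bond.
- Enabling feature: with the linker carbon as a ketone, C1′ is its α-carbon and the carbinol carbon C4′ lies para to C1′, so one β-keto ester carbon plus the five carbons of penta-1,4-dien-3-one make up all of ring B.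
- Forward order: ring A comes intact from (S)-carvone (trans alkylation, reductive alkene transposition); the side chain is extended to an allyl β-keto ester; ring B is closed on it by double Michael addition; decarboxylation and methylenation build the linker; ring B is desymmetrised, brominated and methylated; ring A is epoxidised last.
- Stereochemistry: C2 from carvone; C1 by alkylation anti to isopropenyl; C1′ by a chiral lithium amide; C3′ by bromide equilibration to the equatorial epimer; C4′ by equatorial Grignard attack; C5/C6 by the Shi ketone.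

Key step: step 7

Assumption: the (S,S) enantiomer of lithium bis(1-phenylethyl)amide and the D-fructose-derived Shi ketone are taken to have the required sense, by analogy with 4-tert-butylcyclohexanone and 1-phenylcyclohexene respectively; if either analogy fails, the mirror-image reagent is used with nothing else changed.

**Route**

Step 1
Reactants: 1 (S)-(+)-carvone; 2 methyl bromoacetate
Product: 4 methyl 2-[(1R,6S)-3-methyl-2-oxo-6-(prop-1-en-2-yl)cyclohex-3-en-1-yl]acetate (side chain trans to isopropenyl), via lithium dienolate 3 (not isolated)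
Conditions: LiN(iPr)2, THF, −78 °C; then 2, −78 → −30 °C
Reagents that add atoms: none
Why: Kinetic deprotonation of the enone at C6 gives the cross-conjugated lithium dienolate, and enolate alkylation with the reactive α-bromo ester should occur on the face opposite the adjacent isopropenyl group, setting ring-A C1 trans to the carvone-derived C2 centre.

Step 2
Reactants: 4 keto ester
Product: 5 p-toluenesulfonylhydrazone of 4
Conditions: TsNHNH2, AcOH (cat.), MeOH, 50 °C
Reagents that add atoms: p-toluenesulfonyl hydrazide, Cc1ccc(cc1)S(=O)(=O)NN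
Why: Acid-catalysed condensation of the ketone with the sulfonyl hydrazide (hydrazone formation) creates no new stereocentre, and any enolisation at the α-carbon returns the thermodynamically preferred trans arrangement.

Step 3
Reactants: 5 tosylhydrazone
Product: 8 methyl 2-[(1S,6S)-3-methyl-6-(prop-1-en-2-yl)cyclohex-2-en-1-yl]acetate, via N-boryl hydrazine 6 (not isolated), via allylic diazene 7 (not isolated)
Conditions: catecholborane, CHCl3, 0 °C; then NaOAc·3H2O, reflux
Reagents that add atoms: none
Why: Reductive alkene transposition of an enone tosylhydrazone: hydride adds to the C=N carbon, acetate-induced loss of sulfinate gives the allylic diazene, and its retro-ene loss of N2 delivers hydrogen to the former β-carbon and moves the double bond to C5=C6 of ring A, leaving C1 and C2 untouched and creating no stereocentre.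

Step 4
Reactants: 8 ring-A methyl ester
Product: 9 2-[(1S,6S)-3-methyl-6-(prop-1-en-2-yl)cyclohex-2-en-1-yl]acetic acid
Conditions: LiOH, THF/MeOH/H2O, 23 °C; then cold aq. HCl to pH 3
Reagents that add atoms: lithium hydroxide, [Li+].[OH-]
Why: Ester saponification, in which the stereocentre is β to the carboxyl group and cannot epimerise.

Step 5
Reactants: 9 ring-A acetic acid; 10 Meldrum's acid
Product: 12 allyl 4-[(1S,6S)-3-methyl-6-(prop-1-en-2-yl)cyclohex-2-en-1-yl]-3-oxobutanoate, via acyl Meldrum's acid 11 (not isolated)
Conditions: N,N'-dicyclohexylcarbodiimide, 4-(dimethylamino)pyridine, CH2Cl2, 0 → 23 °C; filter, concentrate; then allyl alcohol, toluene, 90 °C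
Reagents that add atoms: allyl alcohol, C=CCO
Why: Meldrum's acid route to β-keto esters: carbodiimide-mediated C-acylation, then thermal loss of acetone and CO2 to an acylketene that is trapped by allyl alcohol, giving under neutral conditions an ester that can later be removed without acid, which the ring-A alkenes would not tolerate.

Step 6
Reactants: 13 1,5-dichloropentan-3-one
Product: 15 penta-1,4-dien-3-one (cold ether solution, used at once), via 5-chloropent-1-en-3-one 14 (not isolated)
Conditions: Et3N (2.2 equiv), Et2O, 0 °C; filter; trace hydroquinone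
Reagents that add atoms: none
Why: Two-fold E1cB dehydrochlorination of a β-chloro ketone by a tertiary amine gives the dienone, which is kept cold and dilute and used at once because it polymerises on storage.

Step 7
Reactants: 12 allyl β-keto ester; 15 penta-1,4-dien-3-one
Product: 17 allyl 1-{2-[(1S,6S)-3-methyl-6-(prop-1-en-2-yl)cyclohex-2-en-1-yl]acetyl}-4-oxocyclohexane-1-carboxylate, via mono-Michael adduct 16 (not isolated)
Conditions: Cs2CO3 (0.3 equiv), MeCN, 0 °C; slow addition of 15 (1.3 equiv in Et2O); then 23 °C
Reagents that add atoms: none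
Why: Carbonate deprotonates only the doubly activated C2 methylene of 12, whose enolate adds to one vinyl group of 15; proton transfer regenerates a stabilised enolate at the same carbon in 16, which adds to the second vinyl group and closes ring B. The closest known reaction type is the base-mediated double Michael addition of active methylene compounds to divinyl ketones, which gives 4,4-disubstituted cyclohexanones. Ring B closes by a 6-endo-trig conjugate addition, both new C–C bonds ending at the carbon that becomes the methine C1′, with the ring ketone already at C4′. No stereocentre is created in 17, because the centre that appears in 16 becomes a ring carbon on the mirror plane of the new cyclohexanone, and the two ring-A centres are remote and not epimerisable. The step needs double C-alkylation at C2 in preference to reaction at the other α-carbon of the ketone and to oligomerisation of 15; the much higher acidity of the 1,3-dicarbonyl methylene, the catalytic weak base and the slow addition of 15 secure this, and the mild conditions avoid retro-Claisen cleavage and bridged aldol closure of the 1,5-diketone product.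

Step 8
Reactants: 17 4-acyl-4-(allyloxycarbonyl)cyclohexanone
Product: 18 allyl 8-{2-[(1S,6S)-3-methyl-6-(prop-1-en-2-yl)cyclohex-2-en-1-yl]acetyl}-1,4-dioxaspiro[4.5]decane-8-carboxylate
Conditions: ethylene glycol, pyridinium p-toluenesulfonate (cat.), benzene, reflux, Dean–Stark
Reagents that add atoms: ethylene glycol, OCCO
Why: Acid-catalysed ketalisation is selective for the unhindered ring ketone because the other ketone is flanked by a quaternary carbon, and pyridinium tosylate is too weak an acid to protonate the alkenes.

Step 9
Reactants: 18 ketal β-keto ester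
Product: 20 1-(1,4-dioxaspiro[4.5]decan-8-yl)-2-[(1S,6S)-3-methyl-6-(prop-1-en-2-yl)cyclohex-2-en-1-yl]ethan-1-one, via β-keto acid 19 (not isolated)
Conditions: Pd(PPh3)4 (5 mol%), morpholine, THF, 23 °C; then 50 °C
Reagents that add atoms: none
Why: Tsuji–Trost deallylation: zerovalent palladium transfers the allyl group to morpholine and the resulting β-keto acid decarboxylates through its enol on gentle warming, leaving C1′ as a methine that is not stereogenic while ring B is symmetric.

Step 10
Reactants: 20 ketal ketone
Product: 21 8-{3-[(1S,6S)-3-methyl-6-(prop-1-en-2-yl)cyclohex-2-en-1-yl]prop-1-en-2-yl}-1,4-dioxaspiro[4.5]decane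
Conditions: Ph3PCH3Br, KOtBu, THF, 0 → 65 °C
Reagents that add atoms: methyltriphenylphosphonium bromide, C[P+](c1ccccc1)(c1ccccc1)c1ccccc1.[Br-]
Why: Wittig methylenation with the non-stabilised ylide converts the ketone into the 1,1-disubstituted linker alkene; neither α-carbon is stereogenic, so enolisation by the basic ylide is harmless, and the ketal shields the ring ketone.

Step 11
Reactants: 21 ketal triene
Product: 22 4-{3-[(1S,6S)-3-methyl-6-(prop-1-en-2-yl)cyclohex-2-en-1-yl]prop-1-en-2-yl}cyclohexan-1-one
Conditions: aq. HCl (1 M), THF, 23 °C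
Reagents that add atoms: water, O
Why: Acid-catalysed ketal hydrolysis in dilute aqueous acid at room temperature, conditions under which unactivated tri- and 1,1-disubstituted alkenes are not hydrated.

Step 12
Reactants: 22 ring-B ketone
Product: 24 trimethylsilyl enol ether of 22 with the double bond C3′=C4′ and C1′ (R), via lithium enolate 23 (not isolated)
Conditions: (S,S)-bis(1-phenylethyl)amine, n-BuLi, LiCl, Me3SiCl (internal quench), THF, −90 °C; NaHCO3/pentane work-up
Reagents that add atoms: chlorotrimethylsilane, C[Si](C)(C)Cl
Why: Enantiotopic-group-selective deprotonation of a 4-substituted cyclohexanone by a C2-symmetric chiral lithium amide with internal silyl quench removes one of the two axial α-protons, which fixes the enol double bond toward C3′ and thereby makes C1′ stereogenic with the (R) configuration, the ring-A centres being too remote to interfere.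

Step 13
Reactants: 24 silyl enol ether
Product: 26 (2R,4R)-2-bromo-4-{3-[(1S,6S)-3-methyl-6-(prop-1-en-2-yl)cyclohex-2-en-1-yl]prop-1-en-2-yl}cyclohexan-1-one (bromine cis to the C1′ substituent, both equatorial), via trans-bromo ketone 25 (not isolated)
Conditions: N-bromosuccinimide, THF, −78 °C; then LiBr, DMF, 23 °C; chromatography, trans epimer resubmitted to LiBr
Reagents that add atoms: N-bromosuccinimide, O=C1CCC(=O)N1Br; lithium bromide, [Li+].[Br-]
Why: Electrophilic bromination of the silyl enol ether by axial attack gives the kinetic trans bromide 25, and bromide-for-bromide SN2 exchange then inverts only the C–Br carbon without enolisation and should settle on the diequatorial cis epimer favoured in a dipolar solvent, so C3′ is set under thermodynamic control while the regiochemistry fixed in step 12 is kept.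

Step 14
Reactants: 26 cis-α-bromo ketone
Product: 27 (1S,2R,4R)-2-bromo-1-methyl-4-{3-[(1S,6S)-3-methyl-6-(prop-1-en-2-yl)cyclohex-2-en-1-yl]prop-1-en-2-yl}cyclohexan-1-ol
Conditions: MeMgBr, Et2O, −78 °C; aqueous NH4Cl quench at −78 °C
Reagents that add atoms: methylmagnesium bromide, C[Mg]Br
Why: Grignard addition to an α-bromo ketone, in which the reagent should attack from the equatorial direction trans to the equatorial bromine to give the equatorial methyl and the axial hydroxyl cis to bromine (the halohydrin diastereomer normally formed from 2-halocyclohexanones), while the cold quench prevents rearrangement of the magnesium alkoxide.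

Step 15
Reactants: 27 bromohydrin triene
Product: 28 (1S,2R,4R)-2-bromo-1-methyl-4-{3-[(1R,2R,3S,6S)-6-methyl-3-(prop-1-en-2-yl)-7-oxabicyclo[4.1.0]heptan-2-yl]prop-1-en-2-yl}cyclohexan-1-ol (CNP0213097.1)
Conditions: D-fructose-derived Shi ketone (1,2:4,5-di-O-isopropylidene-β-D-erythro-2,3-hexodiulo-2,6-pyranose, 30 mol%), KHSO5 (as 2KHSO5·KHSO4·K2SO4), K2CO3, Bu4NHSO4, MeCN/CH2(OMe)2, aq. Na2B4O7 buffer pH 10.5, −10 → 0 °C
Reagents that add atoms: potassium peroxymonosulfate, [K+].[O-]S(=O)(=O)OO
Why: Shi epoxidation, in which the chiral dioxirane reacts fastest with the electron-rich trisubstituted ring-A alkene (the two 1,1-disubstituted alkenes are poor substrates) and its spiro transition state should deliver oxygen to the face syn to the C1 side chain, the same sense as for 1-phenylcyclohexene, overriding the weak substrate bias, while the cis bromohydrin cannot close to an epoxide at this pH.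

**Compound list**

1 | (S)-(+)-carvone | CC1=CC[C@@H](CC1=O)C(C)=C | starting material
2 | methyl bromoacetate | COC(=O)CBr | starting material
3 | lithium dienolate of 1 (cross-conjugated, enolate toward C6) | [Li]OC1=C[C@@H](C(C)=C)CC=C1C | intermediate (not isolated)
4 | methyl 2-[(1R,6S)-3-methyl-2-oxo-6-(prop-1-en-2-yl)cyclohex-3-en-1-yl]acetate | COC(=O)C[C@@H]1[C@@H](C(C)=C)CC=C(C)C1=O | intermediate
5 | p-toluenesulfonylhydrazone of 4 (C=N geometry not defined) | COC(=O)C[C@@H]1[C@@H](C(C)=C)CC=C(C)C1=NNS(=O)(=O)c1ccc(C)cc1 | intermediate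
6 | N-(catecholboryl) allylic tosylhydrazine from 5 (new C–N carbon of either configuration) | COC(=O)C[C@@H]1[C@@H](C(C)=C)CC=C(C)C1N(NS(=O)(=O)c1ccc(C)cc1)B1Oc2ccccc2O1 | intermediate (not isolated)
7 | allylic diazene from 6 (C–N carbon of either configuration) | COC(=O)C[C@@H]1[C@@H](C(C)=C)CC=C(C)C1N=N | intermediate (not isolated)
8 | methyl 2-[(1S,6S)-3-methyl-6-(prop-1-en-2-yl)cyclohex-2-en-1-yl]acetate | COC(=O)C[C@@H]1[C@@H](C(C)=C)CCC(C)=C1 | intermediate
9 | 2-[(1S,6S)-3-methyl-6-(prop-1-en-2-yl)cyclohex-2-en-1-yl]acetic acid | OC(=O)C[C@@H]1[C@@H](C(C)=C)CCC(C)=C1 | intermediate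
10 | Meldrum's acid (2,2-dimethyl-1,3-dioxane-4,6-dione) | CC1(C)OC(=O)CC(=O)O1 | starting material
11 | acyl Meldrum's acid of 9 (enol form) | CC1(C)OC(=O)C(=C(O)C[C@@H]2[C@@H](C(C)=C)CCC(C)=C2)C(=O)O1 | intermediate (not isolated)
12 | allyl 4-[(1S,6S)-3-methyl-6-(prop-1-en-2-yl)cyclohex-2-en-1-yl]-3-oxobutanoate | C=CCOC(=O)CC(=O)C[C@@H]1[C@@H](C(C)=C)CCC(C)=C1 | intermediate
13 | 1,5-dichloropentan-3-one | O=C(CCCl)CCCl | starting material
14 | 5-chloropent-1-en-3-one | C=CC(=O)CCCl | intermediate (not isolated)
15 | penta-1,4-dien-3-one | C=CC(=O)C=C | intermediate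
16 | mono-Michael adduct of 12 and 15 (both epimers at the new α-carbon) | C=CC(=O)CCC(C(=O)OCC=C)C(=O)C[C@@H]1[C@@H](C(C)=C)CCC(C)=C1 | intermediate (not isolated)
17 | allyl 1-{2-[(1S,6S)-3-methyl-6-(prop-1-en-2-yl)cyclohex-2-en-1-yl]acetyl}-4-oxocyclohexane-1-carboxylate | C=CCOC(=O)C1(CCC(=O)CC1)C(=O)C[C@@H]1[C@@H](C(C)=C)CCC(C)=C1 | intermediate
18 | allyl 8-{2-[(1S,6S)-3-methyl-6-(prop-1-en-2-yl)cyclohex-2-en-1-yl]acetyl}-1,4-dioxaspiro[4.5]decane-8-carboxylate | C=CCOC(=O)C1(CCC2(CC1)OCCO2)C(=O)C[C@@H]1[C@@H](C(C)=C)CCC(C)=C1 | intermediate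
19 | β-keto acid from 18 | OC(=O)C1(CCC2(CC1)OCCO2)C(=O)C[C@@H]1[C@@H](C(C)=C)CCC(C)=C1 | intermediate (not isolated)
20 | 1-(1,4-dioxaspiro[4.5]decan-8-yl)-2-[(1S,6S)-3-methyl-6-(prop-1-en-2-yl)cyclohex-2-en-1-yl]ethan-1-one | O=C(C[C@@H]1[C@@H](C(C)=C)CCC(C)=C1)C1CCC2(CC1)OCCO2 | intermediate
21 | 8-{3-[(1S,6S)-3-methyl-6-(prop-1-en-2-yl)cyclohex-2-en-1-yl]prop-1-en-2-yl}-1,4-dioxaspiro[4.5]decane | C=C(C[C@@H]1[C@@H](C(C)=C)CCC(C)=C1)C1CCC2(CC1)OCCO2 | intermediate
22 | 4-{3-[(1S,6S)-3-methyl-6-(prop-1-en-2-yl)cyclohex-2-en-1-yl]prop-1-en-2-yl}cyclohexan-1-one | C=C(C[C@@H]1[C@@H](C(C)=C)CCC(C)=C1)C1CCC(=O)CC1 | intermediate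
23 | lithium enolate of 22 (enolate toward C3′, C1′ R) | C=C(C[C@@H]1[C@@H](C(C)=C)CCC(C)=C1)[C@@H]1CCC(O[Li])=CC1 | intermediate (not isolated)
24 | trimethylsilyl enol ether of 22 (double bond C3′=C4′, C1′ R) | C=C(C[C@@H]1[C@@H](C(C)=C)CCC(C)=C1)[C@@H]1CCC(O[Si](C)(C)C)=CC1 | intermediate
25 | (2S,4R)-2-bromo ketone, bromine trans to the C1′ substituent (axial) | C=C(C[C@@H]1[C@@H](C(C)=C)CCC(C)=C1)[C@@H]1CCC(=O)[C@@H](Br)C1 | intermediate (not isolated)
26 | (2R,4R)-2-bromo-4-{3-[(1S,6S)-3-methyl-6-(prop-1-en-2-yl)cyclohex-2-en-1-yl]prop-1-en-2-yl}cyclohexan-1-one, bromine cis (equatorial) | C=C(C[C@@H]1[C@@H](C(C)=C)CCC(C)=C1)[C@@H]1CCC(=O)[C@H](Br)C1 | intermediate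
27 | (1S,2R,4R)-2-bromo-1-methyl-4-{3-[(1S,6S)-3-methyl-6-(prop-1-en-2-yl)cyclohex-2-en-1-yl]prop-1-en-2-yl}cyclohexan-1-ol | C=C(C[C@@H]1[C@@H](C(C)=C)CCC(C)=C1)[C@@H]1CC[C@](C)(O)[C@H](Br)C1 | intermediate
28 | CNP0213097.1: (1S,2R,4R)-2-bromo-1-methyl-4-{3-[(1R,2R,3S,6S)-6-methyl-3-(prop-1-en-2-yl)-7-oxabicyclo[4.1.0]heptan-2-yl]prop-1-en-2-yl}cyclohexan-1-ol | C=C(C[C@@H]1[C@@H](C(=C)C)CC[C@]2(C)O[C@H]12)[C@@H]1CC[C@](C)(O)[C@H](Br)C1 | target

**Step count and risks**

Total: 15 steps. Longest linear sequence: 14 steps from 1 (steps 1–5 and 7–15); step 6 is a one-step side branch.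

Most likely to fail:

1. Step 13. The bromide equilibration may not favour the equatorial (cis) bromide strongly enough, so that material cycles between epimers and elimination to the enone begins to compete. Fallback: set C3′ by kinetic protonation instead of equilibration. The crude mixture of 25 and 26 from the bromination is treated with Me3SiOTf/Et3N (CH2Cl2, 0 °C) to give the bromine-bearing silyl enol ether F1. Buffered desilylation (Bu4NF, AcOH, THF, −78 °C) then protonates C3′ from the axial direction, the same stereoelectronic preference that makes the kinetic bromide axial, which should leave bromine equatorial. This sets out from the 25/26 mixture and returns at 26.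

2. Step 15. Oxygen delivery may follow the substrate's own preference for the face anti to the C1 side chain, or oxidation may spill over to the 1,1-disubstituted alkenes. Fallback: drop reagent control and separate by reactivity. From 27, one equivalent of dimethyldioxirane (acetone, −40 °C) gives 28 together with the anti epoxide F2. The mixture is then warmed with pyrrolidine in aqueous ethanol (70 °C). Only F2 can open by trans-diaxial attack at its secondary carbon C6 (for 28 the diaxial opening would have to occur at the tertiary C5), giving the polar amino alcohol F3, which is removed by chromatography. This sets out from 27 and returns at 28.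

3. Step 7. The dienone may oligomerise faster than it is captured, or the sequence may stall at the mono-adduct. Fallback: close ring B by double alkylation instead of double conjugate addition. 13 is ketalised (ethylene glycol, TsOH, benzene, reflux) to 2,2-bis(2-chloroethyl)-1,3-dioxolane F4, and NaI in acetone converts it into 2,2-bis(2-iodoethyl)-1,3-dioxolane F5. Treatment of 12 with F5 and Cs2CO3 (DMF, 23 → 50 °C) gives the mono-alkylated keto ester F6, which closes by 6-exo-tet displacement at the same carbon. This sets out from 12 and returns at the ketal 18, after step 8.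

**Further compounds**

F1 | step 13 | {[(4R)-2-bromo-4-{3-[(1S,6S)-3-methyl-6-(prop-1-en-2-yl)cyclohex-2-en-1-yl]prop-1-en-2-yl}cyclohex-1-en-1-yl]oxy}trimethylsilane | C=C(C[C@@H]1[C@@H](C(C)=C)CCC(C)=C1)[C@@H]1CCC(O[Si](C)(C)C)=C(Br)C1
F2 | step 15 | anti epoxide, epimer of 28 at both epoxide carbons (oxygen anti to the C1 side chain) | C=C(C[C@@H]1[C@@H](C(=C)C)CC[C@@]2(C)O[C@@H]12)[C@@H]1CC[C@](C)(O)[C@H](Br)C1
F3 | step 15 | amino alcohol from F2: pyrrolidin-1-yl at ring-A C6 cis to the C1 side chain, tertiary hydroxyl at C5 trans to it | C=C(C[C@@H]1[C@@H](C(=C)C)CC[C@@](C)(O)[C@@H]1N1CCCC1)[C@@H]1CC[C@](C)(O)[C@H](Br)C1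
F4 | step 7 | 2,2-bis(2-chloroethyl)-1,3-dioxolane | ClCCC1(CCCl)OCCO1
F5 | step 7 | 2,2-bis(2-iodoethyl)-1,3-dioxolane | ICCC1(CCI)OCCO1
F6 | step 7 | mono-alkylated keto ester from 12 and F5 (both epimers at the α-carbon) | C=CCOC(=O)C(CCC1(CCI)OCCO1)C(=O)C[C@@H]1[C@@H](C(C)=C)CCC(C)=C1
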